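**Retrosynthetic overview**

1. Target 19 ⇐ chromone 18 (four benzyl ethers removed) ⇐ silyl enol ether 17 ⇐ chromanone 16: the C2=C3 bond of the chromone is introduced late, after the stereocentre is in place.
2. 16 ⇐ aldehyde–enone 15 by a carbene-catalysed intramolecular Stetter reaction that forms C3–C4 and closes the pyranone, the only ring made in the route. The feature used: chromone C4 is an aroyl carbon whose benzo ring carries O1 on the neighbouring carbon C8a, and C3 is bonded to the side-chain carbon that is α to the 2-hydroxy-4-methoxyphenyl ketone. C4 can therefore be the formyl carbon of a salicylaldehyde, and C3 the β-carbon of an E-enone hung on it through O1–C2.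
3. 15 ⇐ E-allylic alcohol 12 + 4-benzyloxy-2-hydroxybenzaldehyde 14 by Mitsunobu etherification, so the aromatic aldehyde never needs masking.
4. 12 ⇐ β,β-diaryl ketone 6 + silyloxyacetaldehyde 7 (aldol addition, dehydration, desilylation); 6 ⇐ acetophenone 2 + aldehyde 3 (chalcone) + arylboronic acid 5 (conjugate addition).

Key step: step 9

The enantiomer of the aminoindanol-derived triazolium salt that sends the acyl carbon to the Si face of the enone β-carbon is used in step 9; a first run shows which one that is.

**Route**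

Step 1
Reactants: 1 paeonol (2-hydroxy-4-methoxyacetophenone)
Product: 2 1-[2-(benzyloxy)-4-methoxyphenyl]ethan-1-one
Conditions: BnBr, K2CO3, DMF, 60 °C
Reagents that add atoms: benzyl bromide, BrCc1ccccc1
Why: Williamson etherification of the chelated phenol; the benzyl ether blocks flavanone formation in step 2 and leaves with the other benzyl groups at the end.

Step 2
Reactants: 2 1-[2-(benzyloxy)-4-methoxyphenyl]ethan-1-one; 3 4-(benzyloxy)benzaldehyde
Product: 4 (E)-1-[2-(benzyloxy)-4-methoxyphenyl]-3-[4-(benzyloxy)phenyl]prop-2-en-1-one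
Conditions: KOH, EtOH, rt
Reagents that add atoms: none
Why: Claisen–Schmidt condensation of a methyl ketone with a non-enolisable aldehyde; E1cB loss of water should give the E-chalcone.

Step 3
Reactants: 4 (E)-chalcone; 5 [4-(benzyloxy)phenyl]boronic acid
Product: 6 1-[2-(benzyloxy)-4-methoxyphenyl]-3,3-bis[4-(benzyloxy)phenyl]propan-1-one
Conditions: [RhCl(cod)]2 (cat.), aq. KOH, 1,4-dioxane/H2O, 50 °C
Reagents that add atoms: none
Why: Rhodium-catalysed conjugate addition of an arylboronic acid to an enone (Hayashi–Miyaura type, run without a chiral ligand); the two β-aryl groups are identical, so no stereocentre arises.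

Step 4
Reactants: 6 1-[2-(benzyloxy)-4-methoxyphenyl]-3,3-bis[4-(benzyloxy)phenyl]propan-1-one; 7 [(tert-butyldimethylsilyl)oxy]acetaldehyde
Product: 9 1-[2-(benzyloxy)-4-methoxyphenyl]-2-{bis[4-(benzyloxy)phenyl]methyl}-4-[(tert-butyldimethylsilyl)oxy]-3-hydroxybutan-1-one (mixture of racemic diastereomers), via lithium Z-enolate 8 (not isolated)
Conditions: LiN(i-Pr)2, THF, −78 °C; then 7, −78 °C; aq. NH4Cl
Reagents that add atoms: none
Why: Directed aldol addition: the ketone has a single enolisable position and the aldehyde is added to the preformed enolate; the diastereomer mixture does not matter because both new centres become sp2 in step 5.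

Step 5
Reactants: 9 β-hydroxy ketone
Product: 11 (E)-1-[2-(benzyloxy)-4-methoxyphenyl]-2-{bis[4-(benzyloxy)phenyl]methyl}-4-[(tert-butyldimethylsilyl)oxy]but-2-en-1-one, via β-mesylate 10 (not isolated)
Conditions: MsCl, Et3N, CH2Cl2, 0 °C; then DBU, 0 °C → rt
Reagents that add atoms: none
Why: Mesylation and E1cB elimination; the isomer with CH2O trans to the aroyl group (E) is expected to prevail because a cis β-substituent would force the aroyl group out of conjugation, and the geometry is to be checked by NOE between OCH2 and the Ar2CH hydrogen.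

Step 6
Reactants: 11 silyl ether
Product: 12 (E)-1-[2-(benzyloxy)-4-methoxyphenyl]-2-{bis[4-(benzyloxy)phenyl]methyl}-4-hydroxybut-2-en-1-one
Conditions: HF·pyridine, pyridine, THF, 0 °C → rt
Reagents that add atoms: none
Why: Fluoride cleavage of the Si–O bond under buffered, non-basic conditions that leave the enone alone; any Z-isomer carried along should close to a lactol and dehydrate to a furan, which is far less polar and is separated here.

Step 7
Reactants: 13 2,4-dihydroxybenzaldehyde
Product: 14 4-(benzyloxy)-2-hydroxybenzaldehyde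
Conditions: BnBr, NaHCO3, MeCN, 80 °C
Reagents that add atoms: benzyl bromide, BrCc1ccccc1
Why: Regioselective Williamson etherification; the 2-hydroxyl is hydrogen-bonded to the formyl group, so the weak base should ionise and alkylate only the 4-hydroxyl.

Step 8
Reactants: 12 E-allylic alcohol; 14 4-(benzyloxy)-2-hydroxybenzaldehyde
Product: 15 (E)-4-(benzyloxy)-2-({3-[2-(benzyloxy)-4-methoxybenzoyl]-4,4-bis[4-(benzyloxy)phenyl]but-2-en-1-yl}oxy)benzaldehyde
Conditions: PPh3, DIAD, THF, 0 °C → rt
Reagents that add atoms: none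
Why: Mitsunobu etherification of a primary allylic alcohol with an acidic phenol (SN2 at CH2); the free aldehyde and the alkene geometry should be untouched.

Step 9
Reactants: 15 aldehyde–enone
Product: 16 (3S)-7-(benzyloxy)-3-{(2R)-1-[2-(benzyloxy)-4-methoxyphenyl]-3,3-bis[4-(benzyloxy)phenyl]-1-oxopropan-2-yl}chroman-4-one
Conditions: the appropriate enantiomer of cis-2-(pentafluorophenyl)-5a,10b-dihydro-4H,6H-indeno[2,1-b][1,2,4]triazolo[4,3-d][1,4]oxazin-2-ium tetrafluoroborate (20 mol%), KN(SiMe3)2 (20 mol%), toluene, rt, HN(SiMe3)2 removed in vacuo; then 15, toluene, 23 °C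
Reagents that add atoms: none
Why: The triazolylidene adds to the formyl group of 15 and, after proton shift, gives the Breslow intermediate, whose acyl-anion carbon (future C4) attacks the β-carbon of the tethered enone (future C3); protonation of the enolate and release of the carbene complete the cycle. The closest known reaction type is the enantio- and diastereoselective intramolecular Stetter reaction of salicylaldehyde ethers carrying α,β-disubstituted Michael acceptors, which gives 3-substituted chroman-4-ones. The pyranone ring closes in a 6-exo-trig mode as the C3–C4 bond forms. Ring centre C3 is set by the catalyst, whose indane wall shields one face of the Breslow intermediate so that the Si face of the β-carbon is attacked; the side-chain centre is set by the E geometry of the alkene together with internal transfer of the Breslow hydroxyl proton to the enolate carbon on the face that has just received the acyl group, a net syn addition that turns 3S into 2R in the side chain. The step needs conjugate addition to beat benzoin-type and aryloxide-expulsion pathways, which the ortho O–CH2 tether secures by holding the ketone-activated β-CH within reach, and it needs internal proton transfer to beat external protonation, which the geometrically pure E-enone and the amine-free carbene secure. Diastereomers are to be removed by chromatography at this stage, because after aromatisation a side-chain epimer would become the enantiomer of 18.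

Step 10
Reactants: 16 chromanone
Product: 17 (2R)-1-[2-(benzyloxy)-4-methoxyphenyl]-2-{7-(benzyloxy)-4-[(tert-butyldimethylsilyl)oxy]-2H-chromen-3-yl}-3,3-bis[4-(benzyloxy)phenyl]propan-1-one
Conditions: TBSOTf, Et3N, CH2Cl2, −20 → 0 °C
Reagents that add atoms: tert-butyldimethylsilyl trifluoromethanesulfonate, CC(C)(C)[Si](C)(C)OS(=O)(=O)C(F)(F)F
Why: Soft enolisation (silyl triflate and amine) should act on the ring ketone, whose endocyclic enol ether forms without strain, and not on the side-chain ketone, whose fully substituted enol ether would suffer severe allylic 1,3-strain; only ring centre C3 is erased.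

Step 11
Reactants: 17 silyl enol ether
Product: 18 7-(benzyloxy)-3-{(2R)-1-[2-(benzyloxy)-4-methoxyphenyl]-3,3-bis[4-(benzyloxy)phenyl]-1-oxopropan-2-yl}-4H-chromen-4-one
Conditions: DDQ, 2,4,6-collidine, CH2Cl2, 0 °C
Reagents that add atoms: none
Why: DDQ oxidation of a silyl enol ether to the enone: hydride leaves C2 of the 4-silyloxy-2H-chromene to give a 4-silyloxybenzopyrylium ion that loses silicon. This should be fast at 0 °C, whereas dehydrogenating the free ketone needs hot DDQ, which would also attack the electron-rich diarylmethine C–H.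

Step 12
Reactants: 18 tetrabenzyl chromone
Product: 19 7-hydroxy-3-[(2R)-1-(2-hydroxy-4-methoxyphenyl)-3,3-bis(4-hydroxyphenyl)-1-oxopropan-2-yl]-4H-chromen-4-one
Conditions: BCl3, pentamethylbenzene, CH2Cl2, −78 °C; MeOH quench, aqueous work-up
Reagents that add atoms: none
Why: Lewis-acid cleavage of aryl benzyl ethers with a non-Lewis-basic cation scavenger; at −78 °C the methyl ether should survive, and the absence of base protects the enolisable side-chain centre.

**Compound list**

1 | paeonol (2-hydroxy-4-methoxyacetophenone) | COc1ccc(C(C)=O)c(O)c1 | starting material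
2 | 1-[2-(benzyloxy)-4-methoxyphenyl]ethan-1-one | COc1ccc(C(C)=O)c(OCc2ccccc2)c1 | intermediate
3 | 4-(benzyloxy)benzaldehyde | O=Cc1ccc(OCc2ccccc2)cc1 | starting material
4 | (E)-1-[2-(benzyloxy)-4-methoxyphenyl]-3-[4-(benzyloxy)phenyl]prop-2-en-1-one | COc1ccc(C(=O)/C=C/c2ccc(OCc3ccccc3)cc2)c(OCc2ccccc2)c1 | intermediate
5 | [4-(benzyloxy)phenyl]boronic acid | OB(O)c1ccc(OCc2ccccc2)cc1 | starting material
6 | 1-[2-(benzyloxy)-4-methoxyphenyl]-3,3-bis[4-(benzyloxy)phenyl]propan-1-one | COc1ccc(C(=O)CC(c2ccc(OCc3ccccc3)cc2)c2ccc(OCc3ccccc3)cc2)c(OCc2ccccc2)c1 | intermediate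
7 | [(tert-butyldimethylsilyl)oxy]acetaldehyde | O=CCO[Si](C)(C)C(C)(C)C | starting material
8 | lithium Z-enolate of 6 | [Li]O/C(=C\C(c1ccc(OCc2ccccc2)cc1)c1ccc(OCc2ccccc2)cc1)c1ccc(OC)cc1OCc1ccccc1 | intermediate (not isolated)
9 | 1-[2-(benzyloxy)-4-methoxyphenyl]-2-{bis[4-(benzyloxy)phenyl]methyl}-4-[(tert-butyldimethylsilyl)oxy]-3-hydroxybutan-1-one, mixture of racemic diastereomers | COc1ccc(C(=O)C(C(O)CO[Si](C)(C)C(C)(C)C)C(c2ccc(OCc3ccccc3)cc2)c2ccc(OCc3ccccc3)cc2)c(OCc2ccccc2)c1 | intermediate
10 | β-mesylate of 9 | COc1ccc(C(=O)C(C(OS(C)(=O)=O)CO[Si](C)(C)C(C)(C)C)C(c2ccc(OCc3ccccc3)cc2)c2ccc(OCc3ccccc3)cc2)c(OCc2ccccc2)c1 | intermediate (not isolated)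
11 | (E)-1-[2-(benzyloxy)-4-methoxyphenyl]-2-{bis[4-(benzyloxy)phenyl]methyl}-4-[(tert-butyldimethylsilyl)oxy]but-2-en-1-one | CC(C)(C)[Si](C)(C)OC/C=C(/C(=O)c1ccc(OC)cc1OCc1ccccc1)C(c1ccc(OCc2ccccc2)cc1)c1ccc(OCc2ccccc2)cc1 | intermediate
12 | (E)-1-[2-(benzyloxy)-4-methoxyphenyl]-2-{bis[4-(benzyloxy)phenyl]methyl}-4-hydroxybut-2-en-1-one | OC/C=C(/C(=O)c1ccc(OC)cc1OCc1ccccc1)C(c1ccc(OCc2ccccc2)cc1)c1ccc(OCc2ccccc2)cc1 | intermediate
13 | 2,4-dihydroxybenzaldehyde | O=Cc1ccc(O)cc1O | starting material
14 | 4-(benzyloxy)-2-hydroxybenzaldehyde | O=Cc1ccc(OCc2ccccc2)cc1O | intermediate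
15 | (E)-4-(benzyloxy)-2-({3-[2-(benzyloxy)-4-methoxybenzoyl]-4,4-bis[4-(benzyloxy)phenyl]but-2-en-1-yl}oxy)benzaldehyde | O=Cc1ccc(OCc2ccccc2)cc1OC/C=C(/C(=O)c3ccc(OC)cc3OCc4ccccc4)C(c5ccc(OCc6ccccc6)cc5)c7ccc(OCc8ccccc8)cc7 | intermediate (key-step precursor)
16 | (3S)-7-(benzyloxy)-3-{(2R)-1-[2-(benzyloxy)-4-methoxyphenyl]-3,3-bis[4-(benzyloxy)phenyl]-1-oxopropan-2-yl}chroman-4-one | COc1ccc(C(=O)[C@@H]([C@H]2COc3cc(OCc4ccccc4)ccc3C2=O)C(c5ccc(OCc6ccccc6)cc5)c7ccc(OCc8ccccc8)cc7)c(OCc9ccccc9)c1 | intermediate (key-step product)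
17 | (2R)-1-[2-(benzyloxy)-4-methoxyphenyl]-2-{7-(benzyloxy)-4-[(tert-butyldimethylsilyl)oxy]-2H-chromen-3-yl}-3,3-bis[4-(benzyloxy)phenyl]propan-1-one | COc1ccc(C(=O)[C@@H](C2=C(O[Si](C)(C)C(C)(C)C)c3ccc(OCc4ccccc4)cc3OC2)C(c5ccc(OCc6ccccc6)cc5)c7ccc(OCc8ccccc8)cc7)c(OCc9ccccc9)c1 | intermediate
18 | 7-(benzyloxy)-3-{(2R)-1-[2-(benzyloxy)-4-methoxyphenyl]-3,3-bis[4-(benzyloxy)phenyl]-1-oxopropan-2-yl}-4H-chromen-4-one | COc1ccc(C(=O)[C@@H](c2coc3cc(OCc4ccccc4)ccc3c2=O)C(c5ccc(OCc6ccccc6)cc5)c7ccc(OCc8ccccc8)cc7)c(OCc9ccccc9)c1 | intermediate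
19 | 7-hydroxy-3-[(2R)-1-(2-hydroxy-4-methoxyphenyl)-3,3-bis(4-hydroxyphenyl)-1-oxopropan-2-yl]-4H-chromen-4-one | COc1ccc(C(=O)[C@@H](c2coc3cc(O)ccc3c2=O)C(c2ccc(O)cc2)c2ccc(O)cc2)c(O)c1 | target

**Step count and risks**

Total step count: 12. Longest linear sequence: 11 steps (steps 1–6 and 8–12); step 7 is a one-step side branch.

Steps most likely to fail:

Step 9. The Breslow intermediate may add only sluggishly to an enone whose α-carbon carries the bulky diarylmethyl branch. The carbene, acting as a base, could then expel the aryloxide or give benzoin-type products, and external protonation of the enolate would erode the relay of configuration to the side chain. The fallback sets out from 15 and forms the same C3–C4 bond by a radical chain instead of polar carbene catalysis. A thiol-catalysed acyl-radical cyclisation (tert-dodecanethiol, AIBN, chlorobenzene, 80 °C; 6-exo attack of the aroyl radical on the unhindered β-CH, then hydrogen transfer from the thiol) should give the racemic chromanone F1 as a diastereomer mixture. The conditions of steps 10 and 11 would then give the racemic silyl enol ether F2 and the racemic chromone F3. Preparative HPLC on a chiral stationary phase separates the R enantiomer, and the route is rejoined at 18.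

Step 10. Silylation and deprotonation may take place at the side-chain ketone, or the amine may epimerise the side-chain centre once it has become allylic, and enolisation at the hindered C3 may stay incomplete. The fallback sets out from 16 and avoids the enol ether altogether: aerobic dehydrogenation with Pd(OCOCF3)2 (cat.) in DMSO under O2 at 80 °C, in which a divalent palladium enolate at C3 undergoes β-hydride elimination toward C2. It gives 18 directly, makes no new compound (F0) and rejoins the route at 18.

Step 12. Within the boron chelate of the liberated 2-hydroxyaryl ketone the side-chain centre may enolise and lose enantiopurity, or the cleavage may stall before the fourth benzyl group or go on to the methyl ether. The fallback sets out from 18 and removes the benzyl groups reductively under neutral conditions: H2 (1 atm), palladium on carbon (Pd/C), EtOAc/THF, rt, stopped before the chromone C2=C3 bond is reduced. It gives 19 directly and makes no new compound (F0).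

**Further compounds**

F1 | step 9 | racemic 7-(benzyloxy)-3-{1-[2-(benzyloxy)-4-methoxyphenyl]-3,3-bis[4-(benzyloxy)phenyl]-1-oxopropan-2-yl}chroman-4-one, diastereomer mixture | COc1ccc(C(=O)C(C2COc3cc(OCc4ccccc4)ccc3C2=O)C(c5ccc(OCc6ccccc6)cc5)c7ccc(OCc8ccccc8)cc7)c(OCc9ccccc9)c1
F2 | step 9 | racemic 1-[2-(benzyloxy)-4-methoxyphenyl]-2-{7-(benzyloxy)-4-[(tert-butyldimethylsilyl)oxy]-2H-chromen-3-yl}-3,3-bis[4-(benzyloxy)phenyl]propan-1-one | COc1ccc(C(=O)C(C2=C(O[Si](C)(C)C(C)(C)C)c3ccc(OCc4ccccc4)cc3OC2)C(c5ccc(OCc6ccccc6)cc5)c7ccc(OCc8ccccc8)cc7)c(OCc9ccccc9)c1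
F3 | step 9 | racemic 7-(benzyloxy)-3-{1-[2-(benzyloxy)-4-methoxyphenyl]-3,3-bis[4-(benzyloxy)phenyl]-1-oxopropan-2-yl}-4H-chromen-4-one | COc1ccc(C(=O)C(c2coc3cc(OCc4ccccc4)ccc3c2=O)C(c5ccc(OCc6ccccc6)cc5)c7ccc(OCc8ccccc8)cc7)c(OCc9ccccc9)c1
F0 | step 10 | none | none
F0 | step 12 | none | none
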